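# Proposed synthesis of sideroxylonal C by malonyl/3-oxoglutarate construction of ring B

## Analysis of the target

Sideroxylonal C (22) is a 2-arylchroman. Ring A (C4a to C8a) is fused to the pyran ring C (O1, C2, C3, C4), and C2 carries a second benzene ring B. Both aromatic rings are fully substituted phloroglucinol units. Ring A has hydroxyls at C5 and C7 (its third oxygen is O1) and formyl groups at C6 and C8. Ring B has hydroxyls at C2', C4' and C6' and formyl groups at C3' and C5'.

The three stereocentres are contiguous: C2 (aryl), C3 (isopropyl) and C4 (isobutyl), all R, with 2,3-trans and 3,4-trans relationships. Aryl and isobutyl therefore lie on one face and isopropyl on the other.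

The molecule carries four aldehydes and five phenols. The C2–O1 bond is a benzylic aryl ether ortho and para to ring B hydroxyls, so it can ionise to a quinone methide under acid or base. C2 is thus epimerisable, whereas C3 and C4 are fixed once made. The difficulty is threefold: three adjacent tertiary carbons, each with a bulky group, as one enantiomer; two hexasubstituted arenes; and four formyl groups.

The strategy rests on the local symmetry of ring B. C1' bears the chroman, C2' and C6' bear oxygen, C3' and C5' bear carbonyl carbons, and C4' bears oxygen. C1' with C2' and C6' is a 2-substituted malonyl unit. C3', C4', C5' and the two formyl carbons are a 3-oxoglutarate. Ring B can therefore be grown on C2 after the stereotriad is complete.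

## Retrosynthetic reasoning

**22 to 21.** The five phenols are traced back to methyl ethers. Methyl is chosen because ring A arrives as a dimethyl ether from 1 and because these ethers survive organometallic, basic, reducing and Lewis-acidic steps. In 21 every methoxy group is ortho to a formyl group, so the last step can rely on chelation-assisted cleavage by a boron trihalide.

**21 to 20.** The C6–CHO and C8–CHO bonds of ring A are cut. In 20, ring A is a 1,3,5-trioxygenated ring with exactly two free positions and ring B has none, so an electrophilic formylation has no regiochemical choice. The cut is made late because ring A aldehydes would not survive the enolate chemistry that builds ring B.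

**20 to 19 to 18 to 17.** These are changes of oxidation level and protection only. The formyl carbons of ring B are traced to the ester carbons of 17 (alcohol oxidation, ester reduction), and the three ring B ethers to the free triol.

**17 to 13 and 14 (key disconnection).** Ring B is cut at C2'–C3' and C6'–C5'. This divides it into the malonyl unit of 13 and the oxoglutarate 14, both symmetrical, so no regiochemistry has to be controlled and both future formyl carbons are already attached. Cutting the C2–C1' bond instead would require an intact electron-rich ring B as a nucleophile and two more formylations next to a labile benzylic ether. The forward reaction has to make one intermolecular C-acylation and one ring-closing Claisen condensation. The malonyl unit is used as its dichloride because a dialkyl ester of 12 under alkoxide would be enolised and would open ring C by loss of the ring A phenoxide.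

**13 to 12 to 11.** These steps are activation and unmasking. Benzyl esters are chosen in 11 so that the diacid 12 is released by hydrogenolysis, without base.

**11 to 8 and 9.** The O1–C2 bond (oxa-Michael addition) and the C2=C bond to the malonate carbon (Knoevenagel condensation) are cut. Lactol 8 is the masked hydroxy aldehyde 7. The forward reaction sets C2 under control by C3.

**8 to 4 and 5.** The C3–C4 bond and the hemiacetal O1–C2 bond are cut. This leads to quinone methide 6, released from 4, and to the enamine of aldehyde 5, which brings the isopropyl group. This is the one enantioselective step and it sets C3 and C4.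

**4 to 3 to 1 and 2.** The sulfone comes from the benzylic alcohol, and the C4–CH2 bond from Grignard addition. Starting from aldehyde 1 fixes the position of the side chain between the hydroxyl and a methoxy group.

## Alternatives that were turned down

**Alternative 1:** The pyran ring is cut at C2–C3 and C4–C4a, a cationic oxa-Povarov [4+2].
- **Forward key step:** The mixed acetal A1 of the ring B aldehyde and the ring A phenol ionises under a chiral Brønsted acid. The diene A2 bonds through its isopropyl-bearing terminus to C2, and the allyl cation is trapped by the ortho carbon of ring A to give chroman A3.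
- **For:** It is convergent, and ring C with all three stereocentres forms in one step from simple pieces. On step count it is clearly stronger, at about six steps overall.
- **Against:** The reaction is stepwise and cationic. Three stereocentres and the absolute configuration would have to be dictated by a counter-anion loosely paired with a highly stabilised oxocarbenium ion. The diene can oligomerise, or be attacked at the wrong terminus or by the wrong arene position. The product still needs alkene hydrogenation and four formylations on two electron-rich rings beside a 2-(trialkoxyphenyl) benzylic ether.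
- **Comparison:** The chosen route is longer. In return it sets the absolute configuration by a catalysis type with a firm stereochemical model, relays C2 thermodynamically, and brings ring B in with its carbonyl carbons in place and electron-poor.

**Alternative 2:** The cuts are O1–C2 and C2–C3, a Prins or oxonium-ene annulation.
- **Forward key step:** Phenol A4, which already carries the C4 stereocentre and a 2-methylprop-1-enyl group, condenses with ring B aldehyde A5 under a silyl triflate to an O-aryl oxocarbenium ion. The alkene carbon C3 attacks it and proton loss leaves the isopropenyl chroman A6.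
- **For:** A chair-like closure with equatorial groups is a reliable way to relay C4 to C2 and C3. On this point of diastereocontrol it is at least as strong as the chosen route.
- **Against:** A4 needs its own asymmetric synthesis of a hindered benzylic centre. A4 also pairs a free phenol with a trisubstituted alkene, which under acid can cyclise by hydroalkoxylation to a 2,2-dimethylchroman. Hydrogenation and the same fourfold formylation follow.
- **Comparison:** The total length is similar to the chosen route once A4 is counted. The chosen route sets C3 and C4 together in one catalytic step and avoids the late tetra-formylation.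

**Alternative 3:** The lactol is cut at C4–C4a and O1–C2, an iminium Friedel–Crafts/hemiacetal [3+3].
- **Forward key step:** Enal A7, the self-aldol condensation product of aldehyde 5, is activated by a chiral primary amine. Phenol A8 attacks its β-carbon and then closes the hemiacetal to lactol A9, the same compound as 8.
- **For:** It reaches the lactol in two steps from two cheap achiral materials, one step fewer than here. If ring B were then attached as a ready-made trialkoxybenzene, the whole synthesis would be about half as long as the chosen one.
- **Against:** The iminium ion of an α-isopropyl, β-isobutyl enal is very hindered. Phenols have not been established as partners for α-branched enals under primary-amine catalysis. A8 can also react para to its hydroxyl. The short end game again needs four formylations on a 2-(trialkoxyphenyl)chroman under strong Lewis acid, where C2–O1 ionises readily.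
- **Comparison:** The chosen route reaches the same lactol by a catalysis type known for its substrate class, with the isopropyl group delivered by an unhindered enamine. Its ring B leaves only two formylations, on ring A alone.

Key step: step 7

Remark: the SMILES encodes the (2R,3R,4R) enantiomer. The sense of induction written for step 3 is assigned by analogy with the usual shielding model of the catalyst and would be fixed by the choice of catalyst antipode.

## Route

Step 1
Reactants: 1 2-hydroxy-4,6-dimethoxybenzaldehyde; 2 isobutylmagnesium bromide
Product: 3 rac-2-(1-hydroxy-3-methylbutyl)-3,5-dimethoxyphenol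
Conditions: 2 (2.5 equiv), THF, 0 °C to rt; aq. NH4Cl
Reagents that add atoms: none
Why: Grignard 1,2-addition to the aldehyde after the first equivalent has formed the magnesium phenoxide; the new carbinol centre is racemic on purpose, because it becomes sp2 in quinone methide 6.

Step 2
Reactants: 3 rac-2-(1-hydroxy-3-methylbutyl)-3,5-dimethoxyphenol
Product: 4 rac-3,5-dimethoxy-2-[3-methyl-1-(4-methylbenzenesulfonyl)butyl]phenol
Conditions: 4-MeC6H4SO2Na (1.5 equiv), HCO2H, CH2Cl2/H2O, rt
Reagents that add atoms: sodium 4-methylbenzenesulfinate, Cc1ccc(cc1)S(=O)[O-].[Na+]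
Why: Acid ionises the benzylic alcohol, which is flanked by three oxygen donors, and the sulfinate captures the cation at sulfur (SN1 sulfonylation); the sulfone is a storable precursor that releases 6 with mild base.

Step 3
Reactants: 4 rac-3,5-dimethoxy-2-[3-methyl-1-(4-methylbenzenesulfonyl)butyl]phenol; 5 3-methylbutanal (isovaleraldehyde)
Product: 8 (3R,4R)-4-isobutyl-3-isopropyl-5,7-dimethoxychroman-2-ol (both anomers at C2), via o-quinone methide 6 (not isolated), via hydroxy aldehyde 7 (not isolated)
Conditions: 5 (3 equiv), (S)-2-[diphenyl(trimethylsilyloxy)methyl]pyrrolidine (20 mol %), NaHCO3, CH2Cl2/H2O, 0 °C to rt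
Reagents that add atoms: none
Why: Known amine-catalysed Michael addition/hemiacetalisation of an aldehyde with a quinone methide generated in situ: hydrogencarbonate eliminates sulfinate from 4 to give 6, the enamine of 5 adds to the methide carbon, hydrolysis gives 7 and the phenol closes the lactol. The diphenyl(silyloxy)methyl group shields one face of the E-enamine and sets C3, the synclinal approach of the methide sets C4, and the 3,4-trans lactol is also the more stable diastereomer.

Step 4
Reactants: 8 (3R,4R)-4-isobutyl-3-isopropyl-5,7-dimethoxychroman-2-ol; 9 dibenzyl malonate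
Product: 11 dibenzyl 2-[(2R,3R,4R)-4-isobutyl-3-isopropyl-5,7-dimethoxychroman-2-yl]malonate, via alkylidene malonate 10 (not isolated)
Conditions: piperidine (0.2 equiv), AcOH (0.2 equiv), 4 Å molecular sieves, toluene, 80 °C
Reagents that add atoms: none
Why: Knoevenagel condensation on the open form 7, then 6-exo-trig oxa-Michael addition of the phenol; in 10 the C3–H bond eclipses the alkylidene plane to relieve A(1,3) strain, so the oxygen adds to the face that places the malonyl group trans to isopropyl, which is also the all-equatorial, more stable isomer. Only catalytic amine is present, so the closed chroman is the resting state.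

Step 5
Reactants: 11 dibenzyl 2-[(2R,3R,4R)-4-isobutyl-3-isopropyl-5,7-dimethoxychroman-2-yl]malonate
Product: 12 2-[(2R,3R,4R)-4-isobutyl-3-isopropyl-5,7-dimethoxychroman-2-yl]malonic acid
Conditions: H2 (1 atm), Pd/C, EtOAc, rt
Reagents that add atoms: none
Why: Hydrogenolysis of the two benzyl esters under neutral conditions; alkaline hydrolysis is avoided because an enolised malonate ester would open ring C, and the C2–O1 bond is not benzylic at this stage and is not cleaved.

Step 6
Reactants: 12 2-[(2R,3R,4R)-4-isobutyl-3-isopropyl-5,7-dimethoxychroman-2-yl]malonic acid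
Product: 13 2-[(2R,3R,4R)-4-isobutyl-3-isopropyl-5,7-dimethoxychroman-2-yl]propanedioyl dichloride
Conditions: 1-chloro-N,N,2-trimethylprop-1-en-1-amine (2.2 equiv), CH2Cl2, 0 °C to rt; concentrated and used crude
Reagents that add atoms: 1-chloro-N,N,2-trimethylprop-1-en-1-amine, CC(C)=C(Cl)N(C)C
Why: The α-chloroenamine turns carboxylic acids into acid chlorides under neutral conditions and gives only an amide as by-product; oxalyl chloride with DMF is avoided because it would formylate or acylate the electron-rich ring A.

Step 7
Reactants: 13 2-[(2R,3R,4R)-4-isobutyl-3-isopropyl-5,7-dimethoxychroman-2-yl]propanedioyl dichloride; 14 dimethyl 3-oxopentanedioate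
Product: 17 dimethyl 2,4,6-trihydroxy-5-[(2R,3R,4R)-4-isobutyl-3-isopropyl-5,7-dimethoxychroman-2-yl]isophthalate, via pyranone 15 (not isolated), via triketo triester 16 (not isolated)
Conditions: 14 (1.1 equiv), MgCl2 (1.2 equiv), pyridine (2.5 equiv), CH2Cl2, 0 °C to rt, 13 added last at high dilution; then Mg(OMe)2 (5 equiv), MeOH, 50 °C; 1 M HCl
Reagents that add atoms: none
Why: In the first stage the magnesium chelate of 14 is acylated at one α-carbon by an acid chloride group of 13 (bond C2'–C3'), and the enol oxygen of the ketone then takes the second acid chloride to give pyranone 15, the normal course of a malonyl dichloride with a β-keto ester under MgCl2/pyridine soft enolisation. In the second stage methoxide opens the lactone to the magnesium-chelated triketo triester 16, whose CH2CO2Me carbanion attacks the ester on the chroman-bearing carbon (bond C6'–C5') in a 6-exo-trig Claisen (Dieckmann-type) closure of ring B; three enolisations then give the aromatic triol, and formation of the chelated phenoxide pulls the equilibria. The closest known reaction types are the cyclocondensation of malonate with acetonedicarboxylate esters to phloroglucinol dicarboxylates and the Mg(OMe)2-induced ring switch of 6-(acylmethyl)-4-hydroxypyran-2-ones to phloroglucinols. Both partners are symmetrical about the C1'–C4' axis, so only one substitution pattern can form and the ester groups must stand at C3' and C5'; O- versus C-acylation in the first stage need not be controlled, because both products converge on 17 in the second. The acid chloride is used instead of a malonate ester and alkoxide because an enolised malonate ester would expel the ring A phenoxide from C2 (E1cB, as a flavanone opens to a chalcone) and the alkylidene malonate so exposed would take up the oxoglutarate enolate by Michael addition; here the intermolecular C–C bond is made without strong base and no free carbon nucleophile is left when Mg(OMe)2 is added. No stereocentre is formed; should C2 open at the stage of 16, Claisen closure still leads to 17 because the ring A phenoxide adds back to the resulting quinone methide of ring B, and A(1,3) strain together with the all-equatorial product direct this to the 2,3-trans isomer. Ring A is not acylated, since no strong Lewis acid is present and attack of the tethered acyl group at C8 would require a strained bridged ring through O1 and C8a.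

Step 8
Reactants: 17 dimethyl 2,4,6-trihydroxy-5-[(2R,3R,4R)-4-isobutyl-3-isopropyl-5,7-dimethoxychroman-2-yl]isophthalate
Product: 18 dimethyl 5-[(2R,3R,4R)-4-isobutyl-3-isopropyl-5,7-dimethoxychroman-2-yl]-2,4,6-trimethoxyisophthalate
Conditions: Me2SO4 (4.5 equiv), K2CO3, acetone, reflux
Reagents that add atoms: dimethyl sulfate, COS(=O)(=O)OC
Why: Williamson O-methylation of the three acidic phenols; every carbon of ring B is substituted, so C-methylation would need dearomatisation at a hindered carbon, and the two ester groups make ring B a poor donor, which keeps the C2–O1 bond from opening to a quinone methide under the carbonate base.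

Step 9
Reactants: 18 dimethyl 5-[(2R,3R,4R)-4-isobutyl-3-isopropyl-5,7-dimethoxychroman-2-yl]-2,4,6-trimethoxyisophthalate
Product: 19 {5-[(2R,3R,4R)-4-isobutyl-3-isopropyl-5,7-dimethoxychroman-2-yl]-2,4,6-trimethoxy-1,3-phenylene}dimethanol
Conditions: i-Bu2AlH (6 equiv), CH2Cl2, −78 to 0 °C; aq. KNaC4H4O6 (potassium sodium tartrate)
Reagents that add atoms: none
Why: Hydride reduction of both esters to primary alcohols; the esters lie between two methoxy groups, are twisted out of conjugation and reduce readily, and the tartrate work-up keeps the acid-labile trimethoxybenzylic alcohols away from acid.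

Step 10
Reactants: 19 {5-[(2R,3R,4R)-4-isobutyl-3-isopropyl-5,7-dimethoxychroman-2-yl]-2,4,6-trimethoxy-1,3-phenylene}dimethanol
Product: 20 5-[(2R,3R,4R)-4-isobutyl-3-isopropyl-5,7-dimethoxychroman-2-yl]-2,4,6-trimethoxyisophthalaldehyde
Conditions: MnO2 (20 equiv), CH2Cl2, rt
Reagents that add atoms: none
Why: Heterogeneous benzylic alcohol oxidation that stops at the aldehyde and leaves the ethers and the chroman untouched.

Step 11
Reactants: 20 5-[(2R,3R,4R)-4-isobutyl-3-isopropyl-5,7-dimethoxychroman-2-yl]-2,4,6-trimethoxyisophthalaldehyde
Product: 21 (2R,3R,4R)-2-(3,5-diformyl-2,4,6-trimethoxyphenyl)-4-isobutyl-3-isopropyl-5,7-dimethoxychroman-6,8-dicarbaldehyde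
Conditions: Cl2CHOMe (6 equiv), TiCl4 (6 equiv), CH2Cl2, −20 °C to rt; H2O
Reagents that add atoms: dichloromethyl methyl ether, COC(Cl)Cl; water, O
Why: Rieche formylation (Friedel–Crafts attack of the chlorocarbenium ion formed from the dichloromethyl ether and TiCl4, then hydrolysis); ring A is a 1,3,5-trioxygenated ring with only C6 and C8 free, while ring B has no free position and is deactivated by its formyl groups, so the regiochemistry is fixed. Double formylation of such triethers is known and needs excess reagent at room temperature.

Step 12
Reactants: 21 (2R,3R,4R)-2-(3,5-diformyl-2,4,6-trimethoxyphenyl)-4-isobutyl-3-isopropyl-5,7-dimethoxychroman-6,8-dicarbaldehyde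
Product: 22 sideroxylonal C, (2R,3R,4R)-2-(3,5-diformyl-2,4,6-trihydroxyphenyl)-5,7-dihydroxy-4-isobutyl-3-isopropylchroman-6,8-dicarbaldehyde
Conditions: BCl3 (10 equiv), CH2Cl2, −78 °C to rt; aq. HCl
Reagents that add atoms: none
Why: Chelation-assisted ether cleavage: each of the five methoxy groups is ortho to a formyl group, so BCl3 binds between carbonyl and ether oxygen and chloride removes the methyl group, while the aldehydes are held as boron chelates and released on hydrolysis. C3 and C4 cannot epimerise, and C2, should the C2–O1 bond open transiently, recloses to the favoured 2,3-trans isomer.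

## Compound list

1 | 2-hydroxy-4,6-dimethoxybenzaldehyde | COc1cc(O)c(C=O)c(OC)c1 | starting material
2 | isobutylmagnesium bromide | CC(C)C[Mg]Br | starting material
3 | rac-2-(1-hydroxy-3-methylbutyl)-3,5-dimethoxyphenol | CC(C)CC(O)c1c(OC)cc(OC)cc1O | intermediate
4 | rac-3,5-dimethoxy-2-[3-methyl-1-(4-methylbenzenesulfonyl)butyl]phenol | CC(C)CC(c1c(OC)cc(OC)cc1O)S(=O)(=O)c1ccc(C)cc1 | intermediate
5 | 3-methylbutanal (isovaleraldehyde) | CC(C)CC=O | starting material
6 | 3,5-dimethoxy-6-(3-methylbutylidene)cyclohexa-2,4-dien-1-one (o-quinone methide) | COC1=CC(=O)C(=CCC(C)C)C(OC)=C1 | intermediate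
7 | (2R,3R)-3-(2-hydroxy-4,6-dimethoxyphenyl)-5-methyl-2-(propan-2-yl)hexanal | CC(C)C[C@@H](c1c(OC)cc(OC)cc1O)[C@H](C=O)C(C)C | intermediate
8 | (3R,4R)-4-isobutyl-3-isopropyl-5,7-dimethoxychroman-2-ol (both anomers at C2) | CC(C)C[C@H]1c2c(OC)cc(OC)cc2OC(O)[C@@H]1C(C)C | intermediate
9 | dibenzyl malonate | O=C(CC(=O)OCc1ccccc1)OCc1ccccc1 | starting material
10 | dibenzyl 2-[(2S,3R)-3-(2-hydroxy-4,6-dimethoxyphenyl)-5-methyl-2-(propan-2-yl)hexylidene]malonate (same spatial arrangement as 7) | CC(C)C[C@@H](c1c(OC)cc(OC)cc1O)[C@H](C=C(C(=O)OCc1ccccc1)C(=O)OCc1ccccc1)C(C)C | intermediate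
11 | dibenzyl 2-[(2R,3R,4R)-4-isobutyl-3-isopropyl-5,7-dimethoxychroman-2-yl]malonate | CC(C)C[C@H]1c2c(OC)cc(OC)cc2O[C@@H](C(C(=O)OCc2ccccc2)C(=O)OCc2ccccc2)[C@@H]1C(C)C | intermediate
12 | 2-[(2R,3R,4R)-4-isobutyl-3-isopropyl-5,7-dimethoxychroman-2-yl]malonic acid | CC(C)C[C@H]1c2c(OC)cc(OC)cc2O[C@@H](C(C(=O)O)C(=O)O)[C@@H]1C(C)C | intermediate
13 | 2-[(2R,3R,4R)-4-isobutyl-3-isopropyl-5,7-dimethoxychroman-2-yl]propanedioyl dichloride | CC(C)C[C@H]1c2c(OC)cc(OC)cc2O[C@@H](C(C(=O)Cl)C(=O)Cl)[C@@H]1C(C)C | intermediate
14 | dimethyl 3-oxopentanedioate | COC(=O)CC(=O)CC(=O)OC | starting material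
15 | methyl 4-hydroxy-3-[(2R,3R,4R)-4-isobutyl-3-isopropyl-5,7-dimethoxychroman-2-yl]-6-(2-methoxy-2-oxoethyl)-2-oxo-2H-pyran-5-carboxylate | CC(C)C[C@H]1c2c(OC)cc(OC)cc2O[C@@H](C2=C(O)C(C(=O)OC)=C(CC(=O)OC)OC2=O)[C@@H]1C(C)C | intermediate
16 | dimethyl 2-{2-[(2R,3R,4R)-4-isobutyl-3-isopropyl-5,7-dimethoxychroman-2-yl]-3-methoxy-3-oxopropanoyl}-3-oxopentanedioate (tautomers, two new methine carbons unassigned) | CC(C)C[C@H]1c2c(OC)cc(OC)cc2O[C@@H](C(C(=O)OC)C(=O)C(C(=O)OC)C(=O)CC(=O)OC)[C@@H]1C(C)C | intermediate
17 | dimethyl 2,4,6-trihydroxy-5-[(2R,3R,4R)-4-isobutyl-3-isopropyl-5,7-dimethoxychroman-2-yl]isophthalate | CC(C)C[C@H]1c2c(OC)cc(OC)cc2O[C@@H](c2c(O)c(C(=O)OC)c(O)c(C(=O)OC)c2O)[C@@H]1C(C)C | intermediate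
18 | dimethyl 5-[(2R,3R,4R)-4-isobutyl-3-isopropyl-5,7-dimethoxychroman-2-yl]-2,4,6-trimethoxyisophthalate | CC(C)C[C@H]1c2c(OC)cc(OC)cc2O[C@@H](c2c(OC)c(C(=O)OC)c(OC)c(C(=O)OC)c2OC)[C@@H]1C(C)C | intermediate
19 | {5-[(2R,3R,4R)-4-isobutyl-3-isopropyl-5,7-dimethoxychroman-2-yl]-2,4,6-trimethoxy-1,3-phenylene}dimethanol | CC(C)C[C@H]1c2c(OC)cc(OC)cc2O[C@@H](c2c(OC)c(CO)c(OC)c(CO)c2OC)[C@@H]1C(C)C | intermediate
20 | 5-[(2R,3R,4R)-4-isobutyl-3-isopropyl-5,7-dimethoxychroman-2-yl]-2,4,6-trimethoxyisophthalaldehyde | CC(C)C[C@H]1c2c(OC)cc(OC)cc2O[C@@H](c2c(OC)c(C=O)c(OC)c(C=O)c2OC)[C@@H]1C(C)C | intermediate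
21 | (2R,3R,4R)-2-(3,5-diformyl-2,4,6-trimethoxyphenyl)-4-isobutyl-3-isopropyl-5,7-dimethoxychroman-6,8-dicarbaldehyde | CC(C)C[C@H]1c2c(OC)c(C=O)c(OC)c(C=O)c2O[C@@H](c2c(OC)c(C=O)c(OC)c(C=O)c2OC)[C@@H]1C(C)C | intermediate
22 | sideroxylonal C, (2R,3R,4R)-2-(3,5-diformyl-2,4,6-trihydroxyphenyl)-5,7-dihydroxy-4-isobutyl-3-isopropylchroman-6,8-dicarbaldehyde | CC(C)C[C@H]1c2c(O)c(C=O)c(O)c(C=O)c2O[C@@H](c2c(O)c(C=O)c(O)c(C=O)c2O)[C@@H]1C(C)C | target

## Step count and least certain steps

Total step count: 12. Longest linear sequence: 12 steps, from 1 to 22.

**Step 7 (key step).**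
- **What may go wrong:** During the Mg(OMe)2 stage, ring C may open at C2 by loss of the ring A phenoxide, and the CH2CO2Me carbanion may then add in conjugate fashion to the exposed alkylidene instead of closing by Claisen condensation. The dichloride may also bridge two oxoglutarate molecules in the first stage. The acyl carbons beside the bulky chroman-bearing carbon may react slowly.
- **Fallback:** It sets out from lactol 8 and oxoglutarate 14 and rejoins the route at 17. Ring B is first made on its own. 14 and dimethyl malonate are condensed with NaOMe in MeOH and then heated, the classical cyclocondensation, which is safe here because neither partner carries a base-labile group. This gives dimethyl 2,4,6-trihydroxyisophthalate F1. F1 has one free ring position, C5, and is alkylated there by the oxocarbenium ion of 8 (BF3·OEt2, CH2Cl2, −20 °C). Attack trans to the isopropyl group, and equilibration under the acid, should give 17.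

**Step 3.**
- **What may go wrong:** The alkyl-substituted quinone methide 6 may tautomerise to a 2-alkenylphenol before the enamine adds. Addition to this donor-stabilised methide may be slow. The facial selectivity at C4 may be low or reversed if 6 reacts through the alkene geometry in which the side chain lies beside the carbonyl oxygen.
- **Fallback:** It sets out from aldehyde 5 and returns at lactol 8, and it avoids the quinone methide.
  - 5 is homologated by Wittig reaction with (triphenylphosphoranylidene)acetaldehyde to (E)-5-methylhex-2-enal F2.
  - F2 and 3,5-dimethoxyphenol F3 undergo the established iminium-catalysed Friedel–Crafts/hemiacetalisation with the same (S)-prolinol silyl ether to give (4R)-4-isobutyl-5,7-dimethoxychroman-2-ol F4.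
  - F4 is oxidised (PhI(OAc)2, TEMPO) to (4R)-4-isobutyl-5,7-dimethoxychroman-2-one F5.
  - The lithium enolate of F5 (LiN(i-Pr)2, THF, −78 °C) adds to acetone trans to the isobutyl group to give (3S,4R)-3-(2-hydroxypropan-2-yl)-4-isobutyl-5,7-dimethoxychroman-2-one F6.
  - Dehydration (MsCl, Et3N, then DBU) gives (4S)-4-isobutyl-5,7-dimethoxy-3-(propan-2-ylidene)chroman-2-one F7. The descriptor changes by the sequence rules only; the arrangement at C4 is unchanged.
  - Hydrogenation (H2, Pd/C) and equilibration with DBU give (3R,4R)-4-isobutyl-3-isopropyl-5,7-dimethoxychroman-2-one F8.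
  - i-Bu2AlH at −78 °C reduces F8 to 8.

**Step 4.**
- **What may go wrong:** Knoevenagel condensation may be slow at an α-branched aldehyde that is mostly masked as the lactol. Prolonged heating may lead to deconjugation of 10 and loss of material.
- **Fallback:** It sets out from lactol 8 and returns at malonic acid 12, bypassing 11. 8 is condensed with 2,2-dimethyl-1,3-dioxane-4,6-dione, which reacts with hindered aldehydes at room temperature (pyrrolidinium acetate cat., CH2Cl2). The same oxa-Michael addition closes the ring to 5-[(2R,3R,4R)-4-isobutyl-3-isopropyl-5,7-dimethoxychroman-2-yl]-2,2-dimethyl-1,3-dioxane-4,6-dione F9. Mild aqueous acid (1 M HCl, THF, 40 °C) opens the dioxanedione with loss of acetone to give 12.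

**Step 11.**
- **What may go wrong:** The reaction may stall after the first formylation. The C2–O1 bond may ionise under TiCl4 with loss of configuration at C2. Chelation-driven partial demethylation beside the ring B aldehydes may give mixtures.
- **Fallback:** It sets out from diester 18 and returns at 21. The Rieche formylation is run on 18, whose ring B carries esters that bind the Lewis acid less and do not direct demethylation. This gives dimethyl 5-[(2R,3R,4R)-6,8-diformyl-4-isobutyl-3-isopropyl-5,7-dimethoxychroman-2-yl]-2,4,6-trimethoxyisophthalate F10. i-Bu2AlH reduces all four carbonyl groups to {(2R,3R,4R)-2-[3,5-bis(hydroxymethyl)-2,4,6-trimethoxyphenyl]-4-isobutyl-3-isopropyl-5,7-dimethoxychroman-6,8-diyl}dimethanol F11. MnO2 oxidises the four benzylic alcohols to 21.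

**Step 12.**
- **What may go wrong:** The Lewis acid, held by the C8 formyl group, may cleave the C2–O1 bond, with ring opening and scrambling at C2. The two doubly flanked ethers may be removed incompletely. Formyl groups may be halogenated.
- **Fallback:** It sets out from dialdehyde 20 and returns at 22. The five methyl ethers are removed from 20 with BBr3 (CH2Cl2, −78 °C to rt), at a stage where O1 has no formyl neighbour to direct the Lewis acid onto the ring ether. This gives 5-[(2R,3R,4R)-5,7-dihydroxy-4-isobutyl-3-isopropylchroman-2-yl]-2,4,6-trihydroxyisophthalaldehyde F12. The free, highly nucleophilic ring A is then formylated twice under Vilsmeier–Haack conditions (POCl3, DMF, then aqueous hydrolysis) to give 22.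

## Further compounds

F1 | step 7 | dimethyl 2,4,6-trihydroxyisophthalate | COC(=O)c1c(O)cc(O)c(C(=O)OC)c1O
F2 | step 3 | (E)-5-methylhex-2-enal | CC(C)C/C=C/C=O
F3 | step 3 | 3,5-dimethoxyphenol | COc1cc(O)cc(OC)c1
F4 | step 3 | (4R)-4-isobutyl-5,7-dimethoxychroman-2-ol | CC(C)C[C@H]1c2c(OC)cc(OC)cc2OC(O)C1
F5 | step 3 | (4R)-4-isobutyl-5,7-dimethoxychroman-2-one | CC(C)C[C@H]1c2c(OC)cc(OC)cc2OC(=O)C1
F6 | step 3 | (3S,4R)-3-(2-hydroxypropan-2-yl)-4-isobutyl-5,7-dimethoxychroman-2-one | CC(C)C[C@H]1c2c(OC)cc(OC)cc2OC(=O)[C@@H]1C(C)(C)O
F7 | step 3 | (4S)-4-isobutyl-5,7-dimethoxy-3-(propan-2-ylidene)chroman-2-one | CC(C)C[C@H]1c2c(OC)cc(OC)cc2OC(=O)C1=C(C)C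
F8 | step 3 | (3R,4R)-4-isobutyl-3-isopropyl-5,7-dimethoxychroman-2-one | CC(C)C[C@H]1c2c(OC)cc(OC)cc2OC(=O)[C@@H]1C(C)C
F9 | step 4 | 5-[(2R,3R,4R)-4-isobutyl-3-isopropyl-5,7-dimethoxychroman-2-yl]-2,2-dimethyl-1,3-dioxane-4,6-dione | CC(C)C[C@H]1c2c(OC)cc(OC)cc2O[C@@H](C2C(=O)OC(C)(C)OC2=O)[C@@H]1C(C)C
F10 | step 11 | dimethyl 5-[(2R,3R,4R)-6,8-diformyl-4-isobutyl-3-isopropyl-5,7-dimethoxychroman-2-yl]-2,4,6-trimethoxyisophthalate | CC(C)C[C@H]1c2c(OC)c(C=O)c(OC)c(C=O)c2O[C@@H](c2c(OC)c(C(=O)OC)c(OC)c(C(=O)OC)c2OC)[C@@H]1C(C)C
F11 | step 11 | {(2R,3R,4R)-2-[3,5-bis(hydroxymethyl)-2,4,6-trimethoxyphenyl]-4-isobutyl-3-isopropyl-5,7-dimethoxychroman-6,8-diyl}dimethanol | CC(C)C[C@H]1c2c(OC)c(CO)c(OC)c(CO)c2O[C@@H](c2c(OC)c(CO)c(OC)c(CO)c2OC)[C@@H]1C(C)C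
F12 | step 12 | 5-[(2R,3R,4R)-5,7-dihydroxy-4-isobutyl-3-isopropylchroman-2-yl]-2,4,6-trihydroxyisophthalaldehyde | CC(C)C[C@H]1c2c(O)cc(O)cc2O[C@@H](c2c(O)c(C=O)c(O)c(C=O)c2O)[C@@H]1C(C)C
A1 | alternative 1 | rac-2-[(3,5-dimethoxyphenoxy)(methoxy)methyl]-1,3,5-trimethoxybenzene | COC(Oc1cc(OC)cc(OC)c1)c1c(OC)cc(OC)cc1OC
A2 | alternative 1 | (E)-2,6-dimethylhepta-2,4-diene | CC(C)/C=C/C=C(C)C
A3 | alternative 1 | 2,3-trans-3,4-trans-3-isopropyl-5,7-dimethoxy-4-(2-methylprop-1-enyl)-2-(2,4,6-trimethoxyphenyl)chroman | CC(C)=C[C@H]1c2c(OC)cc(OC)cc2O[C@@H](c2c(OC)cc(OC)cc2OC)[C@@H]1C(C)C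
A4 | alternative 2 | (R)-2-(2,6-dimethylhept-2-en-4-yl)-3,5-dimethoxyphenol | CC(C)C[C@H](C=C(C)C)c1c(OC)cc(OC)cc1O
A5 | alternative 2 | 2,4,6-trimethoxybenzaldehyde | COc1cc(OC)c(C=O)c(OC)c1
A6 | alternative 2 | 2,3-trans-3,4-trans-4-isobutyl-3-isopropenyl-5,7-dimethoxy-2-(2,4,6-trimethoxyphenyl)chroman | CC(C)C[C@H]1c2c(OC)cc(OC)cc2O[C@@H](c2c(OC)cc(OC)cc2OC)[C@@H]1C(C)=C
A7 | alternative 3 | (E)-2-isopropyl-5-methylhex-2-enal | CC(C)C/C=C(\C(C)C)C=O
A8 | alternative 3 | 3,5-dimethoxyphenol | COc1cc(O)cc(OC)c1
A9 | alternative 3 | 3,4-trans-4-isobutyl-3-isopropyl-5,7-dimethoxychroman-2-ol (anomeric mixture) | CC(C)C[C@H]1c2c(OC)cc(OC)cc2OC(O)[C@@H]1C(C)C
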